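Product in these flasks stops short: at 6.00 d Tuesday's run reads 43 % with 11 % of the starting material still there, and Wednesday's reads 40 % with 13 %.

common to all: starting material 0.20 M; free catalyst 0.5 mol%

|  | coupling partner | protic impurity | capture agent | temperature | remark | time |
|---|---|---|---|---|---|---|
| Tuesday's | 1.2 equiv | 0.10 M | 0.010 M | 70 °C | the very flask that is asked about, followed so far |  |
| Wednesday's | 1.2 equiv | 0.10 M | 0.010 M | 65 °C | run made earlier |  |
| flask | 1.20 equiv | 0.100 M | 0.0100 M | 70 °C |  | 8.0 d |

| run | time / d | product / % | starting material / % |
|---|---|---|---|
| Tuesday's | 0.417 | 12 | 67 |
| Tuesday's | 1.25 | 30 | 34 |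
| Tuesday's | 2.50 | 34 | 22 |
| Tuesday's | 4.00 | 38 | 14 |
| Tuesday's | 5.00 | 40 | 14 |
| Tuesday's | 6.00 | 43 | 11 |
| Wednesday's | 0.417 | 7 | 72 |
| Wednesday's | 1.25 | 23 | 47 |
| Wednesday's | 2.50 | 33 | 32 |
| Wednesday's | 4.00 | 39 | 18 |
| Wednesday's | 5.00 | 39 | 14 |
| Wednesday's | 6.00 | 40 | 13 |

(readings scatter by 1.5 percentage points)

- green: at 8.0 d add free catalyst, 100 % of the amount charged, then wait 4.0 d
- amber: change nothing and wait 4.0 d more
- violet: at 8.0 d take out 90 % of the product then present, then wait 4.0 d
- red: at 8.0 d add coupling partner, 100 % of the amount charged, then wait 4.0 d
- grey: at 8.0 d raise the temperature by 10 K, then wait 4.0 d

- product that was removed still counts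
- the analysis behind the earlier runs scatters by 1.5 percentage points, standard deviation
- steps under discussion: catalyst intermediate B <-> free catalyst + product; starting material + protic impurity -> quenched substrate; coupling partner + free catalyst -> catalyst intermediate A; catalyst intermediate A + capture agent -> trapped intermediate; starting material + catalyst intermediate A -> catalyst intermediate B
- additions bring no volume worth counting

- product, in percent of the starting material first charged, at 8.0 d
- which option adds most product ("none" when 2 percentage points or less is all one gets) (green / amber / violet / red / grey / none)
- product present, with what was taken out counted in, in percent of the starting material first charged, after amber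
- product present, with what was taken out counted in, in percent of the starting material first charged, after red

Where did the rest go? Tuesday's run has lost 46.0 % of its charge to something other than product, and the protic impurity, charged at half the starting material, can quench about that much.

Then why does starting material sit unused? Catalyst intermediate A meets either starting material, which carries the round towards product, or capture agent, which removes that catalyst as trapped intermediate. The odds between them (a selectivity factor) follow the share of starting material left, because trapping the catalyst charged takes just 10.0 % of the capture agent. So product made at a low share costs more catalyst.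

Call the catalyst budget the sum, over the run, of each slice of product divided by the mean share of starting material while it formed. Tuesday's readings sum to 1.25 and Wednesday's to 0.918. The late slices carry much scatter and the runs stand at 70 °C and 65 °C, but I take one mean for both, 1.08, assuming both sums are nearly complete.

What can still be bought? From the last readings I put this flask, at 8.0 d, at 41.5 % product and 12.0 % starting material. A fresh charge of catalyst brings a fresh budget, and I let the share decay as in first-order decay, with the budget in place of time. That gives green 7.9 percentage points, against the 2 points mark. Amber, violet, red and grey bring no catalyst, so I keep them under the mark, with amber and red near 41.5 %.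

The forecast gives 44 % (41.5 % to 46.5 %), green as best, 45.5 % after amber and 46 % after red, and says “Fresh catalyst should convert much of the remainder”. Its product at 8.0 d stands above mine.

The flask gives 40.6 %, and green adds 7.6 points, while red ends at 40.7 %, 5.3 points under the forecast.

catalyst intermediate B ⇌ free catalyst + product (K = 0.130 M, k = 330 /h, Ea = 92.0 kJ/mol, ΔH = −35.0 kJ/mol); starting material + protic impurity → quenched substrate (k = 0.400 /M/h, Ea = 93.0 kJ/mol); coupling partner + free catalyst → catalyst intermediate A (k = 13.0 /M/h, Ea = 85.0 kJ/mol); catalyst intermediate A + capture agent → trapped intermediate (k = 530 /M/h, Ea = 70.0 kJ/mol); starting material + catalyst intermediate A → catalyst intermediate B (k = 5500 /M/h, Ea = 58.0 kJ/mol); (constants at 70 °C) At 8.00 d the trapped intermediate holds 99.9 % of the catalyst charged. The budget applied to the 10.9 % of starting material left gives green 7.2 points. In a neighbour flask with 0.040 M of capture agent I scale the budget to a quarter, and that flask's 17.4 % of product then implies a mean share of 64.1 %, between the full charge and the 32.8 % left at its end.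

(The readings were generated by integration for an exercise; the scatter is artificial.)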